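**Retrosynthetic overview**

1. Numbering: C1 (ring C=O beside the carbinol), C2 (acyl-bearing), C3 (enol carbon), C4, C5, C6 (CHOH), C1' (side-chain C=O). The route rests on one feature: the C6 oxygen is γ to C3, so C3, C4, C5, C6 and that oxygen are the γ-lactone of (S)-2-hydroxyglutaric acid, while C2, flanked by C1=O and C1'=O, is an acidic carbon placed to take C3 away from that oxygen.
2. Key disconnection C2–C3: the target is an isomer of the acyl lactone (S)-5-(3-oxo-15-phenylpentadecanoyl)dihydrofuran-2(3H)-one, which base should convert into the carbocycle by intramolecular Claisen acylation.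
3. Disconnection C1–C2 of that precursor: C-acylation of a β-keto ester (C2 from a malonic half-ester, C1' and the chain from 13-phenyltridecanoic acid) by the chloride of the lactone acid from L-glutamic acid, then loss of the tert-butoxycarbonyl group.
4. Side chain: copper-catalysed coupling of 11-bromoundecanoic acid with 2-phenylethylmagnesium bromide.
5. Ring order: the γ-lactone first (step 1, carrying the only stereocentre), the six-membered carbocycle last (step 7), formed as the lactone opens.

Key step: step 7

Assumption: the target is a β-triketone whose enol forms interconvert freely, so the tautomer drawn (enol at C3) stands for the equilibrium mixture; 16 and 17 are written as keto forms although they should be largely enolised.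

**Route**

Step 1
Reactants: 1 L-glutamic acid
Product: 4 (S)-5-oxotetrahydrofuran-2-carboxylic acid, via diazonium carboxylate 2 (not isolated), via α-lactone 3 (not isolated)
Conditions: NaNO2 (1.5 equiv), 2 M aq. HCl, 0 °C → rt, 16 h; evaporation, EtOAc extraction, crystallisation
Reagents that add atoms: none
Why: Nitrous acid deamination of an α-amino acid proceeds with neighbouring-group participation, the α-carboxylate displacing N2 from 2 to give α-lactone 3 (inversion) and the γ-carboxyl group then opening 3 at the same carbon (second inversion), so the γ-lactone closes with net retention and the stereocentre of 4 is the S centre of L-glutamic acid.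

Step 2
Reactants: 4 (S)-5-oxotetrahydrofuran-2-carboxylic acid
Product: 5 (S)-5-oxotetrahydrofuran-2-carbonyl chloride
Conditions: (COCl)2 (1.3 equiv), DMF (cat.), CH2Cl2, 0 °C → rt; evaporation, crude 5 used at once
Reagents that add atoms: oxalyl chloride, ClC(=O)C(=O)Cl
Why: Conversion of a carboxylic acid into its chloride through the catalytic chloroiminium (Vilsmeier-type) species is run without base, so neither the γ-lactone nor the α-oxygenated stereocentre, which is at risk only by base-induced enolisation, is affected.

Step 3
Reactants: 6 (2-bromoethyl)benzene; 7 11-bromoundecanoic acid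
Product: 10 13-phenyltridecanoic acid, via 2-phenylethylmagnesium bromide 8 (not isolated), via chloromagnesium 11-bromoundecanoate 9 (not isolated)
Conditions: 6, Mg turnings, THF, rt → 40 °C (gives 8, 1.5 equiv); 7, MeMgCl (1.0 equiv), THF, −20 °C (gives 9); then 8, Li2CuCl4 (3 mol %), THF, −20 °C → rt; 1 M HCl
Reagents that add atoms: none
Why: Copper-catalysed Grignard cross-coupling of a primary alkyl bromide (Li2CuCl4) joins C11 of the acid to the magnesium-bearing CH2 carbon of 8, the carboxyl group being masked in the flask as magnesium carboxylate 9, which a Grignard reagent does not attack at −20 °C.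

Step 4
Reactants: 10 13-phenyltridecanoic acid; 11 mono-tert-butyl malonate (3-tert-butoxy-3-oxopropanoic acid)
Product: 14 tert-butyl 3-oxo-15-phenylpentadecanoate, via acyl imidazolide 12 (not isolated), via acylmalonic half-ester 13 (not isolated)
Conditions: CDI (1.1 equiv), THF, rt; then 11 (1.5 equiv), MgCl2 (1.5 equiv), Et3N (3 equiv), MeCN, rt → 40 °C; cold 1 M HCl
Reagents that add atoms: none
Why: Decarboxylative Claisen condensation of a malonic half-ester, in which the magnesium-bound enolate of 11 is C-acylated by acyl imidazolide 12 and the acylmalonic acid 13 loses CO2, gives the β-keto ester whose C2 is the future ring carbon C2 and so fixes the site of the next acylation without any choice between the two sides of a ketone.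

Step 5
Reactants: 14 tert-butyl 3-oxo-15-phenylpentadecanoate; 5 (S)-5-oxotetrahydrofuran-2-carbonyl chloride
Product: 16 tert-butyl 3-oxo-2-[(S)-5-oxotetrahydrofuran-2-carbonyl]-15-phenylpentadecanoate, via chloromagnesium enolate 15 (not isolated)
Conditions: MgCl2 (1.1 equiv), pyridine (2.2 equiv), CH2Cl2, 0 °C; then 5 (1.1 equiv), 0 °C → rt; cold 1 M HCl; crude 16 taken on
Reagents that add atoms: none
Why: C-Acylation of a magnesium-chelated β-keto ester enolate by an acid chloride (MgCl2 with a weak amine base) should work because chelate 15 reacts at carbon, the acid chloride carbonyl is far more electrophilic than the lactone carbonyl, and pyridine at 0 °C is too weak a base to enolise 5 at a significant rate, so its stereocentre should pass into 16 unchanged.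

Step 6
Reactants: 16 tert-butyl 3-oxo-2-[(S)-5-oxotetrahydrofuran-2-carbonyl]-15-phenylpentadecanoate
Product: 18 (S)-5-(3-oxo-15-phenylpentadecanoyl)dihydrofuran-2(3H)-one, via diketo acid 17 (not isolated)
Conditions: TFA/CH2Cl2 (1:4), 0 °C → rt; evaporation; toluene, 60 °C
Reagents that add atoms: none
Why: Acidolysis of the tert-butyl ester (E1 loss of isobutene) gives the β,β'-diketo acid 17, which decarboxylates through the usual six-membered cyclic transition state of β-keto acids, while anhydrous acid leaves the γ-lactone closed and its stereocentre untouched.

Step 7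
Reactants: 18 (S)-5-(3-oxo-15-phenylpentadecanoyl)dihydrofuran-2(3H)-one
Product: 22 oleiferinone, via potassium diketonate 19 (not isolated), via bridged alkoxide 20 (not isolated), via potassium triketonate 21 (not isolated)
Conditions: t-BuOK (1.05 equiv), THF, 0 °C → rt (→ 50 °C if closure is slow); then 1 M HCl, 0 °C, to pH 3
Reagents that add atoms: none
Why: One equivalent of t-BuOK removes the proton of the CH2 group between the two ketone carbonyls of 18 (future C1 and C1'), the only site acidic enough, and the central carbon of diketonate 19 adds to the lactone carbonyl carbon (future C3) on the ring face that carries the acyl chain, giving the bridged tetrahedral alkoxide 20, which breaks its C3–O bond so that the former ring oxygen leaves as the C6 alkoxide and at once takes the acidic C2 proton to give triketonate 21. The step belongs to the known family of alkoxide-mediated Dieckmann-type closures in which the central carbon of a 1,3-diketone is acylated by a δ-placed ester or lactone carbonyl to give a 2-acylcyclohexane-1,3-dione, and the bridged adduct 20 has its counterpart in the bridged adducts through which γ-lactones exchange their acyl group with a nucleophile on the γ-substituent. The one ring formed, the carbocycle C1–C6, closes through the new C2–C3 bond in the 6-exo-trig mode. No stereocentre is created: C6 comes from C2 of L-glutamic acid, its C–O bond is not broken, and its hydrogen is not removed because C1 belongs to a monoanionic enolate before and after ring closure and one equivalent of base cannot form a dianion. The selectivity needed is C- over O-acylation, and it is secured by thermodynamics: attack through an enolate oxygen gives only an enol lactone that can revert, whereas the C-acylated product is drained off as 21, a much weaker base than 19, which also drives an isomerisation that gains or loses no atom. Quenching into cold dilute acid should then give 22 as its internally hydrogen-bonded enol without dehydration of the C6 carbinol.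

**Compound list**

1 | L-glutamic acid | N[C@@H](CCC(=O)O)C(=O)O | starting material
2 | (S)-3-carboxy-1-carboxylatopropane-1-diazonium (diazonium carboxylate, inner salt) | N#[N+][C@@H](CCC(=O)O)C(=O)[O-] | intermediate
3 | (R)-3-(3-oxooxiran-2-yl)propanoic acid (α-lactone) | O=C1O[C@@H]1CCC(=O)O | intermediate
4 | (S)-5-oxotetrahydrofuran-2-carboxylic acid | O=C1CC[C@H](O1)C(=O)O | intermediate
5 | (S)-5-oxotetrahydrofuran-2-carbonyl chloride | O=C1CC[C@H](O1)C(=O)Cl | intermediate
6 | (2-bromoethyl)benzene | BrCCc1ccccc1 | starting material
7 | 11-bromoundecanoic acid | OC(=O)CCCCCCCCCCBr | starting material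
8 | 2-phenylethylmagnesium bromide | Br[Mg]CCc1ccccc1 | intermediate
9 | chloromagnesium 11-bromoundecanoate | Cl[Mg]OC(=O)CCCCCCCCCCBr | intermediate
10 | 13-phenyltridecanoic acid | OC(=O)CCCCCCCCCCCCc1ccccc1 | intermediate
11 | mono-tert-butyl malonate (3-tert-butoxy-3-oxopropanoic acid) | CC(C)(C)OC(=O)CC(=O)O | starting material
12 | 1-(13-phenyltridecanoyl)imidazole (acyl imidazolide) | O=C(CCCCCCCCCCCCc1ccccc1)n1ccnc1 | intermediate
13 | 2-(tert-butoxycarbonyl)-3-oxo-15-phenylpentadecanoic acid (acylmalonic half-ester, magnesium salt in the flask, C2 not defined) | CC(C)(C)OC(=O)C(C(=O)O)C(=O)CCCCCCCCCCCCc1ccccc1 | intermediate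
14 | tert-butyl 3-oxo-15-phenylpentadecanoate | CC(C)(C)OC(=O)CC(=O)CCCCCCCCCCCCc1ccccc1 | intermediate
15 | chloromagnesium (Z)-enolate of 14 (chelate) | CC(C)(C)OC(=O)/C=C(\O[Mg]Cl)CCCCCCCCCCCCc1ccccc1 | intermediate
16 | tert-butyl 3-oxo-2-[(S)-5-oxotetrahydrofuran-2-carbonyl]-15-phenylpentadecanoate (C2 labile, not defined) | CC(C)(C)OC(=O)C(C(=O)CCCCCCCCCCCCc1ccccc1)C(=O)[C@@H]1CCC(=O)O1 | intermediate
17 | 3-oxo-2-[(S)-5-oxotetrahydrofuran-2-carbonyl]-15-phenylpentadecanoic acid (diketo acid) | OC(=O)C(C(=O)CCCCCCCCCCCCc1ccccc1)C(=O)[C@@H]1CCC(=O)O1 | intermediate
18 | (S)-5-(3-oxo-15-phenylpentadecanoyl)dihydrofuran-2(3H)-one | O=C1CC[C@H](O1)C(=O)CC(=O)CCCCCCCCCCCCc2ccccc2 | intermediate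
19 | potassium diketonate of 18 | [K+].[O-]C(=CC(=O)CCCCCCCCCCCCc1ccccc1)[C@@H]1CCC(=O)O1 | intermediate
20 | potassium 3-oxo-2-(13-phenyltridecanoyl)-7-oxabicyclo[2.2.1]heptan-1-olate (bridged alkoxide; bridgeheads fixed by the lactone stereocentre, acyl-bearing carbon not defined) | [K+].[O-][C@]12CC[C@H](O1)C(=O)C2C(=O)CCCCCCCCCCCCc1ccccc1 | intermediate
21 | potassium triketonate (potassium salt of 22) | [K+].O=C(CCCCCCCCCCCCc1ccccc1)C1=C([O-])CC[C@H](O)C1=O | intermediate
22 | oleiferinone, (S)-3,6-dihydroxy-2-(13-phenyltridecanoyl)cyclohex-2-en-1-one | O=C(CCCCCCCCCCCCc1ccccc1)C1=C(O)CC[C@H](O)C1=O | target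

**Step count**

Total steps: 7. Longest linear sequence: 5 steps (steps 3, 4, 5, 6, 7 from 7; equally steps 1, 2, 5, 6, 7 from 1).

**Steps most likely to fail**

Step 7.
- What may go wrong: the carbon of diketonate 19 may not reach the tetrahedral stage, because closure onto the lactone carbonyl has to pass through the strained bridged adduct 20. Only reversible O-acylation or slow decomposition would then occur. On the product side, acid-promoted dehydration of the C6 carbinol with aromatisation is possible if the quench is warm or strongly acidic.
- Fallback (sets out from 18, returns at 22): the lactone is given up as the acyl donor, so the reacting ester and the course of ring closure change, not only the medium. NaOMe (3 equiv) in MeOH at rt → 60 °C first transesterifies the lactone to the acyclic hydroxy ester methyl (S)-4-hydroxy-5,7-dioxo-19-phenylnonadecanoate F1, held in the flask as its sodium diketonate. F1 then closes by the ordinary Dieckmann-type cyclisation of a 5,7-dioxo methyl ester: a 6-exo-trig attack of C6 on the ester carbon C1 through a monocyclic tetrahedral intermediate, with loss of methanol. Cold 1 M HCl gives 22. The carbinol carbon again sits beside a monoanionic diketonate and should not be enolised.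

Step 5.
- What may go wrong: loss of configurational purity of the acylating agent by α-deprotonation of its acylpyridinium salt (ketene pathway), and competing O-acylation of the magnesium chelate.
- Fallback (sets out from 4 and 10, returns at 16): the roles of the two halves are exchanged so that the acid chloride carries no stereocentre. Acid 4 is activated with CDI (THF, rt) to 1-[(S)-5-oxotetrahydrofuran-2-carbonyl]imidazole F2. F2 is chain-extended with 11 (MgCl2, Et3N, MeCN) through the acylmalonic half-ester 3-tert-butoxy-3-oxo-2-[(S)-5-oxotetrahydrofuran-2-carbonyl]propanoic acid F3 to tert-butyl 3-oxo-3-[(S)-5-oxotetrahydrofuran-2-yl]propanoate F4. Acid 10 is converted with (COCl)2 and cat. DMF in CH2Cl2 into 13-phenyltridecanoyl chloride F5. The chloromagnesium enolate F6 of F4 (MgCl2, pyridine, CH2Cl2, 0 °C) is then C-acylated by F5 to give 16, the same compound as in the main route. Step 2 is then not needed.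

Step 3.
- What may go wrong: homocoupling of the Grignard reagent, halogen–magnesium exchange, and reduction or elimination of the alkyl bromide, aggravated by poor solubility of the magnesium carboxylate at −20 °C.
- Fallback (sets out from 7, returns at 10): the sp3–sp3 coupling is replaced by acetylide alkylation and hydrogenation. Lithium phenylacetylide F7 (2.2 equiv, from commercial phenylacetylene, C#Cc1ccccc1, and n-BuLi, THF, −78 → 0 °C) converts 7 into lithium 11-bromoundecanoate F8 with its first equivalent. The second equivalent displaces the primary bromide (THF/DMPU, rt → 50 °C) to give, after acidification, 13-phenyltridec-12-ynoic acid F9. H2 (1 atm), Pd/C, EtOAc, rt should saturate the triple bond to give 10.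

**Further compounds**

F1 | step 7 | methyl (S)-4-hydroxy-5,7-dioxo-19-phenylnonadecanoate | COC(=O)CC[C@H](O)C(=O)CC(=O)CCCCCCCCCCCCc1ccccc1
F2 | step 5 | 1-[(S)-5-oxotetrahydrofuran-2-carbonyl]imidazole | O=C([C@@H]1CCC(=O)O1)n1ccnc1
F3 | step 5 | 3-tert-butoxy-3-oxo-2-[(S)-5-oxotetrahydrofuran-2-carbonyl]propanoic acid | CC(C)(C)OC(=O)C(C(=O)O)C(=O)[C@@H]1CCC(=O)O1
F4 | step 5 | tert-butyl 3-oxo-3-[(S)-5-oxotetrahydrofuran-2-yl]propanoate | CC(C)(C)OC(=O)CC(=O)[C@@H]1CCC(=O)O1
F5 | step 5 | 13-phenyltridecanoyl chloride | ClC(=O)CCCCCCCCCCCCc1ccccc1
F6 | step 5 | chloromagnesium (Z)-enolate of F4 | CC(C)(C)OC(=O)/C=C(\O[Mg]Cl)[C@@H]1CCC(=O)O1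
F7 | step 3 | lithium phenylacetylide | [Li]C#Cc1ccccc1
F8 | step 3 | lithium 11-bromoundecanoate | [Li+].[O-]C(=O)CCCCCCCCCCBr
F9 | step 3 | 13-phenyltridec-12-ynoic acid | OC(=O)CCCCCCCCCCC#Cc1ccccc1
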